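The rate constants were chosen freely, and the outcome is calculated.

A solubility in a scheme is easily taken for the ceiling on dissolved target, before asking whether the solution ever gets there.

    starting material + target → side product B (k1 = 0.112 /M/s)
    crystals ⇌ target, rate k2*(cs2 - [target]) while solid is left; crystals form when [target] > cs2 (cs2 = 38 mM, k2 = 0.516 /s)
    starting material → side product A (k3 = 0.00387 /s)
    starting material → target (k4 = 0.00382 /s)
starting material 0.10 M; time 3.0 min
- how much target and crystals together there is at 3.0 min, in percent of the starting material charged
- concentration of target in solution at 3.0 min, in percent of saturation
- percentages count the starting material that a species holds: one side product B counts as two
- target is meant together with its crystals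
- solid, in amounts per volume of the solution: crystals
- run time (flask): 3.0 min

Target is made at 0.00382 /s times c(starting material), but it is lost at 0.112 /M/s times c(target) times c(starting material), a pseudo-first-order loss at any given c(starting material). So c(starting material) cancels from the balance, and dissolved target climbs towards the balance level, the concentration at which making equals loss, 34.1 mM. That lies below the solubility, at 89.8% of it, so no crystals are expected, and the level stands at 34.1% of this flask's charge.

The approach to that level is the correction to reckon. Dropping the starting material lost through target, it decays at 0.00769 /s, and the gap to the level shrinks by the exponential of minus the constant 0.112 /M/s times the time integral of c(starting material). This reckoning by hand gives 22.7% of the charge, on the high side for the dropped loss.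

The forecast gives 21.6% and 56.9% of saturation, lower than this reckoning, holding that “no crystals ever form”.

The simulation gives 21.6% and 56.9%, with crystals at 0%, so the forecast stands. Left for 30.0 min, this flask reaches 23.9%, under the balance level. The step to side product B has the largest single effect: without it the flask holds 37.2% instead of 21.6%. The answer for this flask moves by 5 points at charges of 0.0572 M and 0.164 M.

In the neighbour charged with 0.40 M, the same balance level is 8.53% of the charge, and the simulation gives 8.31%.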